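**Plan**

- Retrosynthetic cuts, in order: the C3–O ester bond (side-chain acid removed); the O1–C2 ether bond of the dihydrofuran (ring B); the C3–C(alkenyl) bond, which leads back to 5-acetylsalicylaldehyde and an (E)-3-iodo-2-methylallyl carbonate.
- Enabling feature: C2 carries O1 and is also the allylic carbon next to the isopropenyl C=C. Seen from O1, C2–C(CH3)=CH2 is a 2-methylallyl unit, so ring B can be closed by allylic substitution with the alkene ending up exocyclic.
- Forward: ring A comes from 4'-hydroxyacetophenone; the four-carbon chain is attached by a Nozaki–Hiyama–Kishi coupling; ring B, the only ring made, closes in step 8; the ester side chain (from crotonaldehyde) is joined last.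
- Stereochemistry: C3 from the ligand-controlled chromium addition (R carbinol, which becomes 3S). C2 from face selection on the π-allylpalladium intermediate by a chiral diphosphine, supported by the trans preference of the C3 silyloxy group. The Z alkene from (Z)-2-iodobut-2-enal, carried through a geometry-retaining carbonylation.

Key step: step 8

Assumption: the (S)-oxazoline sulfonamide of step 5 and the (R,R)-diphosphine of step 8 are taken to be the ligand antipodes that give the R carbinol and the 2R ether; if a test run shows the opposite sense, the mirror-image ligand is used in that step and nothing else changes.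

**Route**

Step 1
Reactants: 1 4'-hydroxyacetophenone
Product: 3 5-acetyl-2-hydroxybenzaldehyde, via hydroxymethyl phenol 2 (not isolated)
Conditions: MgCl2, Et3N, (CH2O)n, MeCN, reflux; then 1 M HCl
Reagents that add atoms: formaldehyde (as paraformaldehyde), C=O
Why: Magnesium-mediated ortho-formylation of a phenol (Casnati–Skattebøl reaction), in which the magnesium phenoxide delivers formaldehyde to the free ortho position and the bound benzylic alkoxide is oxidised to the aldehyde by hydride transfer to a second formaldehyde, the para position being blocked by the acetyl group.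

Step 2
Reactants: 3 5-acetyl-2-hydroxybenzaldehyde
Product: 4 5-acetyl-2-(tert-butyldimethylsilyloxy)benzaldehyde
Conditions: TBSCl, imidazole, CH2Cl2, 0 °C to rt
Reagents that add atoms: tert-butyldimethylsilyl chloride, CC(C)(C)[Si](C)(C)Cl
Why: Silylation of a phenol masks the acidic OH, which would otherwise protonate the organochromium reagent of step 5.

Step 3
Reactants: 5 propargyl alcohol
Product: 7 (E)-3-iodo-2-methylprop-2-en-1-ol, via alkenylalane 6 (not isolated)
Conditions: Me3Al (3 equiv), Cp2ZrCl2 (0.25 equiv), CH2Cl2, 0 °C to rt; then I2, THF, −30 to 0 °C; aq. K2CO3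
Reagents that add atoms: trimethylaluminium, C[Al](C)C; iodine, II
Why: Zirconium-catalysed syn carboalumination of a terminal alkyne (Negishi carboalumination) puts methyl on the internal and aluminium on the terminal carbon, and iodinolysis of the C–Al bond with retention should give the E iodide as one isomer.

Step 4
Reactants: 7 (E)-3-iodo-2-methylprop-2-en-1-ol
Product: 8 methyl (2E)-3-iodo-2-methylprop-2-en-1-yl carbonate
Conditions: ClCO2Me, pyridine, CH2Cl2, 0 °C
Reagents that add atoms: methyl chloroformate, COC(=O)Cl
Why: Acylation of the primary alcohol with a chloroformate installs the leaving group that palladium will ionise in step 8.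

Step 5
Reactants: 4 5-acetyl-2-(tert-butyldimethylsilyloxy)benzaldehyde; 8 methyl (2E)-3-iodo-2-methylprop-2-en-1-yl carbonate
Product: 10 methyl (2E,4R)-4-[5-acetyl-2-(tert-butyldimethylsilyloxy)phenyl]-4-hydroxy-2-methylbut-2-en-1-yl carbonate, via trimethylsilyl ether 9 (not isolated)
Conditions: CrCl2 (10 mol %), (S)-N-[2-(4-isopropyl-4,5-dihydrooxazol-2-yl)-6-methylphenyl]methanesulfonamide (11 mol %), Et3N (20 mol %), NiCl2·(2,9-dimethyl-1,10-phenanthroline) (2 mol %), Mn (2 equiv), Me3SiCl (1.5 equiv), LiCl, MeCN, rt; then 10% aq. citric acid, MeOH, 0 °C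
Reagents that add atoms: none
Why: Catalytic asymmetric Nozaki–Hiyama–Kishi reaction, in which zerovalent nickel inserts into the C–I bond, the alkenyl group passes to chromium held by the chiral sulfonamide, and the alkenylchromium species adds to the aldehyde face chosen by the ligand to set the R carbinol, while the aryl ketone, the carbonate and the aryl silyl ether are inert to organochromium reagents and Me3SiCl with Mn turns the chromium over.

Step 6
Reactants: 10 methyl (2E,4R)-4-[5-acetyl-2-(tert-butyldimethylsilyloxy)phenyl]-4-hydroxy-2-methylbut-2-en-1-yl carbonate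
Product: 11 methyl (2E,4R)-4-[5-acetyl-2-(tert-butyldimethylsilyloxy)phenyl]-4-(tert-butyldimethylsilyloxy)-2-methylbut-2-en-1-yl carbonate
Conditions: TBSOTf, 2,6-lutidine, CH2Cl2, −78 °C
Reagents that add atoms: tert-butyldimethylsilyl triflate, CC(C)(C)[Si](C)(C)OS(=O)(=O)C(F)(F)F
Why: Silyl triflate silylation of a hindered secondary alcohol is fast at −78 °C, where the weak base 2,6-lutidine does not enolise the aryl methyl ketone, and the C–O bond of the stereocentre is not broken.

Step 7
Reactants: 11 methyl (2E,4R)-4-[5-acetyl-2-(tert-butyldimethylsilyloxy)phenyl]-4-(tert-butyldimethylsilyloxy)-2-methylbut-2-en-1-yl carbonate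
Product: 12 methyl (2E,4R)-4-(5-acetyl-2-hydroxyphenyl)-4-(tert-butyldimethylsilyloxy)-2-methylbut-2-en-1-yl carbonate
Conditions: KHF2, MeOH, rt
Reagents that add atoms: none
Why: Chemoselective desilylation, since KHF2 in methanol cleaves the silyl ether of an acidic phenol (a good leaving group from silicon) far faster than an alkyl silyl ether and leaves the methyl carbonate alone.

Step 8
Reactants: 12 methyl (2E,4R)-4-(5-acetyl-2-hydroxyphenyl)-4-(tert-butyldimethylsilyloxy)-2-methylbut-2-en-1-yl carbonate
Product: 13 1-[(2R,3S)-3-(tert-butyldimethylsilyloxy)-2-(prop-1-en-2-yl)-2,3-dihydro-1-benzofuran-5-yl]ethan-1-one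
Conditions: Pd2(dba)3·CHCl3 (2.5 mol %), (R,R)-N,N'-(cyclohexane-1,2-diyl)bis[2-(diphenylphosphino)benzamide] (7.5 mol %), CH2Cl2, rt
Reagents that add atoms: none
Why: Zerovalent palladium ionises the primary allylic carbonate with loss of CO2 and methoxide, the methoxide deprotonates the acidic para-acyl phenol, and the phenoxide attacks the internal terminus of the 2-methyl-π-allyl complex anti to the metal, which forms O1–C2 and leaves the isopropenyl group outside the new ring. The closest known reaction type is the intramolecular Tsuji–Trost asymmetric allylic O-alkylation, by which phenols carrying an allylic carbonate side chain are cyclised to 2-alkenyl dihydrobenzofurans and chromans. Ring B closes in the 5-exo mode, and the alternative attack at the CH2 terminus would be a 7-endo closure enclosing an E alkene and should not compete. C2 is controlled by the allyl face that carries palladium: the two faces exchange by π–σ–π shift through the unsubstituted CH2 terminus, the chiral diphosphine selects the face whose backside attack gives 2R, and the silyloxy group on the neighbouring C3 adds a substrate bias toward the trans ring. The step needs trans diastereoselectivity, which is backed up because the product is an allyl ether of an acidic phenol and can re-ionise under the catalyst, so that any cis ether should drain toward the more stable trans isomer. Chemoselectivity is secured because only the carbonate is a leaving group for palladium, so the silyl ether, the aryl ketone and the C3 stereocentre, which lies outside the allyl system, are untouched.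

Step 9
Reactants: 13 1-[(2R,3S)-3-(tert-butyldimethylsilyloxy)-2-(prop-1-en-2-yl)-2,3-dihydro-1-benzofuran-5-yl]ethan-1-one
Product: 14 1-[(2R,3S)-3-hydroxy-2-(prop-1-en-2-yl)-2,3-dihydro-1-benzofuran-5-yl]ethan-1-one
Conditions: Bu4NF, AcOH (1:1), THF, 0 °C to rt
Reagents that add atoms: none
Why: Fluoride desilylation buffered with acetic acid frees the C3 alcohol without generating a basic alkoxide, and neither stereocentre is involved in the Si–O cleavage.

Step 10
Reactants: 15 (E)-crotonaldehyde
Product: 16 (Z)-2-iodobut-2-enal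
Conditions: I2, K2CO3, DMAP (0.2 equiv), THF/H2O 1:1, rt
Reagents that add atoms: iodine, II
Why: Amine-catalysed α-iodination of an enal (Baylis–Hillman-type conjugate addition, iodination of the enolate, elimination of the amine) gives the Z iodide, in which iodine is cis to the β-methyl group.

Step 11
Reactants: 16 (Z)-2-iodobut-2-enal
Product: 17 (Z)-2-iodobut-2-en-1-ol
Conditions: NaBH4, CeCl3·7H2O, MeOH, 0 °C
Reagents that add atoms: none
Why: Luche 1,2-reduction of the enal leaves the C–I bond and the alkene geometry unchanged.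

Step 12
Reactants: 17 (Z)-2-iodobut-2-en-1-ol
Product: 18 tert-butyl{[(2Z)-2-iodobut-2-en-1-yl]oxy}dimethylsilane
Conditions: TBSCl, imidazole, CH2Cl2, rt
Reagents that add atoms: tert-butyldimethylsilyl chloride, CC(C)(C)[Si](C)(C)Cl
Why: Silylation of the primary alcohol gives an ether that, unlike an acetate, is not lost by β-elimination from the alkenylpalladium species of step 13 and is not displaced during the acylation of step 14.

Step 13
Reactants: 18 tert-butyl{[(2Z)-2-iodobut-2-en-1-yl]oxy}dimethylsilane
Product: 19 (2Z)-2-[(tert-butyldimethylsilyloxy)methyl]but-2-enoic acid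
Conditions: Pd(OAc)2 (5 mol %), PPh3 (10 mol %), CO (1 atm), Et3N, H2O, DMF, 50 °C; then aq. citric acid
Reagents that add atoms: carbon monoxide, [C-]#[O+]; water, O
Why: Palladium-catalysed hydroxycarbonylation of an alkenyl iodide, in which oxidative addition, CO insertion and hydrolysis of the acylpalladium species all retain the alkene geometry, so the carboxyl group ends up cis to the methyl group (Z).

Step 14
Reactants: 14 1-[(2R,3S)-3-hydroxy-2-(prop-1-en-2-yl)-2,3-dihydro-1-benzofuran-5-yl]ethan-1-one; 19 (2Z)-2-[(tert-butyldimethylsilyloxy)methyl]but-2-enoic acid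
Product: 21 (2R,3S)-5-acetyl-2-(prop-1-en-2-yl)-2,3-dihydro-1-benzofuran-3-yl (2Z)-2-[(tert-butyldimethylsilyloxy)methyl]but-2-enoate, via mixed anhydride 20 (not isolated)
Conditions: 2,4,6-trichlorobenzoyl chloride, Et3N, toluene, rt; then 14, DMAP, toluene, rt
Reagents that add atoms: none
Why: Yamaguchi esterification, in which DMAP attacks the less hindered acyl group of the mixed anhydride and the acylpyridinium salt acylates the secondary alcohol at room temperature, conditions under which angelate-type Z acids are expected to keep their geometry, and C3 keeps its configuration because its C–O bond is not broken.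

Step 15
Reactants: 21 (2R,3S)-5-acetyl-2-(prop-1-en-2-yl)-2,3-dihydro-1-benzofuran-3-yl (2Z)-2-[(tert-butyldimethylsilyloxy)methyl]but-2-enoate
Product: 22 (2R,3S)-5-acetyl-2-(prop-1-en-2-yl)-2,3-dihydro-1-benzofuran-3-yl (2Z)-2-(hydroxymethyl)but-2-enoate
Conditions: HF·pyridine, pyridine, THF, 0 °C to rt
Reagents that add atoms: none
Why: Fluoride desilylation under buffered, non-basic conditions removes the primary silyl ether without cleaving or shifting the benzylic ester.

Step 16
Reactants: 22 (2R,3S)-5-acetyl-2-(prop-1-en-2-yl)-2,3-dihydro-1-benzofuran-3-yl (2Z)-2-(hydroxymethyl)but-2-enoate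
Product: 23 (2R,3S)-5-acetyl-2-(prop-1-en-2-yl)-2,3-dihydro-1-benzofuran-3-yl (2Z)-2-(acetoxymethyl)but-2-enoate
Conditions: Ac2O, pyridine, CH2Cl2, 0 °C to rt
Reagents that add atoms: acetic anhydride, CC(=O)OC(C)=O
Why: Acetylation of the primary allylic alcohol with Ac2O/pyridine, run without DMAP so that the allylic acetate formed is not exposed to a nucleophilic catalyst that could displace it in the SN2' sense.

**Compound list**

1 | 4'-hydroxyacetophenone | CC(=O)c1ccc(O)cc1 | starting material
2 | 1-[4-hydroxy-3-(hydroxymethyl)phenyl]ethan-1-one (magnesium-bound, not isolated) | CC(=O)c1ccc(O)c(CO)c1 | intermediate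
3 | 5-acetyl-2-hydroxybenzaldehyde | CC(=O)c1ccc(O)c(C=O)c1 | intermediate
4 | 5-acetyl-2-(tert-butyldimethylsilyloxy)benzaldehyde | CC(=O)c1ccc(O[Si](C)(C)C(C)(C)C)c(C=O)c1 | intermediate
5 | propargyl alcohol | C#CCO | starting material
6 | dimethyl[(1E)-3-(dimethylalumanyloxy)-2-methylprop-1-en-1-yl]alumane (not isolated) | C/C(=C\[Al](C)C)CO[Al](C)C | intermediate
7 | (E)-3-iodo-2-methylprop-2-en-1-ol | C/C(=C\I)CO | intermediate
8 | methyl (2E)-3-iodo-2-methylprop-2-en-1-yl carbonate | C/C(=C\I)COC(=O)OC | intermediate
9 | trimethylsilyl ether of 10 (not isolated) | CC(=O)c1ccc(O[Si](C)(C)C(C)(C)C)c(c1)[C@H](O[Si](C)(C)C)/C=C(\C)COC(=O)OC | intermediate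
10 | methyl (2E,4R)-4-[5-acetyl-2-(tert-butyldimethylsilyloxy)phenyl]-4-hydroxy-2-methylbut-2-en-1-yl carbonate | CC(=O)c1ccc(O[Si](C)(C)C(C)(C)C)c(c1)[C@H](O)/C=C(\C)COC(=O)OC | intermediate
11 | methyl (2E,4R)-4-[5-acetyl-2-(tert-butyldimethylsilyloxy)phenyl]-4-(tert-butyldimethylsilyloxy)-2-methylbut-2-en-1-yl carbonate | CC(=O)c1ccc(O[Si](C)(C)C(C)(C)C)c(c1)[C@H](O[Si](C)(C)C(C)(C)C)/C=C(\C)COC(=O)OC | intermediate
12 | methyl (2E,4R)-4-(5-acetyl-2-hydroxyphenyl)-4-(tert-butyldimethylsilyloxy)-2-methylbut-2-en-1-yl carbonate (precursor of the key step) | CC(=O)c1ccc(O)c(c1)[C@H](O[Si](C)(C)C(C)(C)C)/C=C(\C)COC(=O)OC | intermediate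
13 | 1-[(2R,3S)-3-(tert-butyldimethylsilyloxy)-2-(prop-1-en-2-yl)-2,3-dihydro-1-benzofuran-5-yl]ethan-1-one (trans; product of the key step) | C=C(C)[C@H]1Oc2ccc(C(C)=O)cc2[C@@H]1O[Si](C)(C)C(C)(C)C | intermediate
14 | 1-[(2R,3S)-3-hydroxy-2-(prop-1-en-2-yl)-2,3-dihydro-1-benzofuran-5-yl]ethan-1-one | C=C(C)[C@H]1Oc2ccc(C(C)=O)cc2[C@@H]1O | intermediate
15 | (E)-crotonaldehyde | C/C=C/C=O | starting material
16 | (Z)-2-iodobut-2-enal | C/C=C(\I)C=O | intermediate
17 | (Z)-2-iodobut-2-en-1-ol | C/C=C(\I)CO | intermediate
18 | tert-butyl{[(2Z)-2-iodobut-2-en-1-yl]oxy}dimethylsilane | C/C=C(\I)CO[Si](C)(C)C(C)(C)C | intermediate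
19 | (2Z)-2-[(tert-butyldimethylsilyloxy)methyl]but-2-enoic acid | C/C=C(\C(=O)O)CO[Si](C)(C)C(C)(C)C | intermediate
20 | mixed anhydride of 19 with 2,4,6-trichlorobenzoic acid (not isolated) | C/C=C(\C(=O)OC(=O)c1c(Cl)cc(Cl)cc1Cl)CO[Si](C)(C)C(C)(C)C | intermediate
21 | (2R,3S)-5-acetyl-2-(prop-1-en-2-yl)-2,3-dihydro-1-benzofuran-3-yl (2Z)-2-[(tert-butyldimethylsilyloxy)methyl]but-2-enoate | C=C(C)[C@H]1Oc2ccc(C(C)=O)cc2[C@@H]1OC(=O)/C(=C\C)CO[Si](C)(C)C(C)(C)C | intermediate
22 | (2R,3S)-5-acetyl-2-(prop-1-en-2-yl)-2,3-dihydro-1-benzofuran-3-yl (2Z)-2-(hydroxymethyl)but-2-enoate | C=C(C)[C@H]1Oc2ccc(C(C)=O)cc2[C@@H]1OC(=O)/C(=C\C)CO | intermediate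
23 | (2R,3S)-5-acetyl-2-(prop-1-en-2-yl)-2,3-dihydro-1-benzofuran-3-yl (2Z)-2-(acetoxymethyl)but-2-enoate, CNP0289095.1 | C=C(C)[C@H]1Oc2ccc(C(C)=O)cc2[C@@H]1OC(=O)/C(=C\C)COC(C)=O | target

**Totals**

Total step count: 16. Longest linear sequence: 10 steps (1, 2, 5, 6, 7, 8, 9, 14, 15, 16 from 4'-hydroxyacetophenone; the propargyl alcohol branch 3, 4, 5–9, 14–16 is equally long).

**Steps most likely to fail, with fallbacks**

Step 8. What may go wrong: poor facial selectivity at the allyl terminus if catalyst and substrate preferences oppose each other, or β-hydride loss from the hindered allyl complex to a diene. The fallback sets out from 10 and comes back at 13. It sets C2 by an SN2 epoxide opening in place of the palladium step.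
- m-CPBA (NaHCO3, CH2Cl2, 0 °C) should epoxidise 10 on the face of the hydroxyl group in the conformer that avoids A(1,3) strain with the cis methyl group, giving the threo epoxy alcohol F1.
- TBSCl and imidazole in DMF should give its silyl ether F2.
- K2CO3 in MeOH (rt to 40 °C) should free the phenoxide, which opens the epoxide at the secondary carbon (5-exo, inversion) while the carbonate is methanolysed, giving the trans diol F3.
- 1,1'-Thiocarbonyldiimidazole (toluene, 80 °C) should give the cyclic thionocarbonate F4.
- Corey–Winter olefination of F4 with 1,3-dimethyl-2-phenyl-1,3,2-diazaphospholidine (THF, 40 °C) should turn the diol carbons into the isopropenyl group and give 13.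

Step 5. What may go wrong: loss of enantiocontrol in the chromium addition, for instance through a ligand-free background reaction, or consumption of the allylic carbonate by low-valent nickel. The fallback sets out from 4 and 8 and comes back at 10. It replaces asymmetric catalysis by a racemic coupling followed by kinetic resolution.
- The coupling run without the chiral ligand (CrCl2 cat., NiCl2 cat., Mn, Me3SiCl, DMF/DME, rt) should give the racemic trimethylsilyl ether F5 and, after the same citric acid work-up, the racemic allylic alcohol F6.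
- Sharpless kinetic resolution of F6 [Ti(OiPr)4, D-(−)-diisopropyl tartrate, t-BuOOH (about 0.6 equiv), 4 Å molecular sieves, CH2Cl2, −20 °C] should epoxidise the S enantiomer to the erythro epoxy alcohol F7 and leave the R alcohol 10, which is separated by chromatography.

Step 14. What may go wrong: Z-to-E isomerisation of the activated acid by reversible conjugate addition of DMAP, or ionisation of the benzylic C3–O bond with aromatisation to the benzofuran. The fallback sets out from 14 and 18 and comes back at 21; no new compound is formed on the way (F0). The ester is made by palladium-catalysed alkoxycarbonylation of the alkenyl iodide 18 in the presence of alcohol 14 [Pd(OAc)2, PPh3, CO (1 atm), Et3N, DMF, 50 °C]. The acylpalladium species formed with retention of geometry is intercepted directly by the alcohol, so no free activated acid is present and no nucleophilic amine catalyst is needed.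

**Further compounds**

F1 | step 8 | methyl {(2R,3R)-3-[(S)-[5-acetyl-2-(tert-butyldimethylsilyloxy)phenyl](hydroxy)methyl]-2-methyloxiran-2-yl}methyl carbonate (threo) | CC(=O)c1ccc(O[Si](C)(C)C(C)(C)C)c(c1)[C@H](O)[C@H]1O[C@]1(C)COC(=O)OC
F2 | step 8 | methyl {(2R,3R)-3-[(S)-[5-acetyl-2-(tert-butyldimethylsilyloxy)phenyl](tert-butyldimethylsilyloxy)methyl]-2-methyloxiran-2-yl}methyl carbonate | CC(=O)c1ccc(O[Si](C)(C)C(C)(C)C)c(c1)[C@H](O[Si](C)(C)C(C)(C)C)[C@H]1O[C@]1(C)COC(=O)OC
F3 | step 8 | 1-[(2S,3S)-3-(tert-butyldimethylsilyloxy)-2-[(2R)-1,2-dihydroxypropan-2-yl]-2,3-dihydro-1-benzofuran-5-yl]ethan-1-one (trans) | C[C@@](O)(CO)[C@H]1Oc2ccc(C(C)=O)cc2[C@@H]1O[Si](C)(C)C(C)(C)C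
F4 | step 8 | 1-[(2S,3S)-3-(tert-butyldimethylsilyloxy)-2-[(4R)-4-methyl-2-thioxo-1,3-dioxolan-4-yl]-2,3-dihydro-1-benzofuran-5-yl]ethan-1-one | C[C@]3(OC(=S)OC3)[C@H]1Oc2ccc(C(C)=O)cc2[C@@H]1O[Si](C)(C)C(C)(C)C
F5 | step 5 | racemic methyl (2E)-4-[5-acetyl-2-(tert-butyldimethylsilyloxy)phenyl]-2-methyl-4-(trimethylsilyloxy)but-2-en-1-yl carbonate | CC(=O)c1ccc(O[Si](C)(C)C(C)(C)C)c(c1)C(O[Si](C)(C)C)/C=C(\C)COC(=O)OC
F6 | step 5 | racemic methyl (2E)-4-[5-acetyl-2-(tert-butyldimethylsilyloxy)phenyl]-4-hydroxy-2-methylbut-2-en-1-yl carbonate | CC(=O)c1ccc(O[Si](C)(C)C(C)(C)C)c(c1)C(O)/C=C(\C)COC(=O)OC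
F7 | step 5 | methyl {(2R,3R)-3-[(R)-[5-acetyl-2-(tert-butyldimethylsilyloxy)phenyl](hydroxy)methyl]-2-methyloxiran-2-yl}methyl carbonate (erythro) | CC(=O)c1ccc(O[Si](C)(C)C(C)(C)C)c(c1)[C@@H](O)[C@H]1O[C@]1(C)COC(=O)OC
F0 | step 14 | none | none
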